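The hydroazulene is cut back to a cis-fused decalin (ring A = C1–C6, ring B = C1, C6–C10). The key step exploits the triad C6(O)–C5–C1(quaternary), C5 and C1 being the atoms shared by the cyclopentane and the cycloheptane: a semipinacol 1,2-shift moves angular C1 from the C6 carbinol to C5 as a C5 sulfonate leaves. One operation forms the C1–C5 bond, contracts ring A to the cyclopentane, expands ring B to the C6 cycloheptanone and sets the trans fusion by inversion at C5. The precursor is an all-cis 4,5,6-trioxygenated decalin: O4 silylated to disarm the competing C3 shift, O5 an equatorial mesylate, O6 free, C8 methyl equatorial, C9 ketalised.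

Key step: step 7

Remarks on the chemistry
- Numbering (decalins and hydroazulenes alike): C1 angular carbon with CH3; C2, C3 CH2; C4 isopropyl carbinol; C5; C6; C7; C8 (CH3); C9 ketal/ketone; C10 CH2 between C9 and C1. β is the face of the C1 methyl.
- Structure correction: monoketal 2 is racemic at the methine next to the ketal (later C8), and that centre cannot epimerise. The auxiliary controls only C1, so two C8 epimers must form; a single C8 configuration cannot come out of the Michael step.
- Assumption: the two C8-epimeric enones can be separated by chromatography at 9. The 8β epimer is carried on because its methyl is equatorial in the reactive chair–chair conformer of 15; an 8α methyl would be axial and syn to C5. C8 is erased in step 13, so the other epimer can be processed in the same way.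
- Precursor redesign: the C3–C4 bond is as well aligned with the C5 leaving group as the C1–C6 bond, so O4 is silylated before the shift.

Step 1
Reactants: 1 2,5-dimethylcyclohexane-1,4-dione
Product: 2 6,9-dimethyl-1,4-dioxaspiro[4.5]decan-8-one (racemic, both diastereomers)
Conditions: HOCH2CH2OH (1.0 equiv), p-TsOH (cat.), PhMe, reflux, Dean–Stark
Reagents that add atoms: ethylene glycol, OCCO
Why: Acid-catalysed acetalisation with azeotropic removal of water; the two carbonyls are equivalent by symmetry, so only one monoketal can form, and dione and bis-ketal are recycled by re-equilibration.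

Step 2
Reactants: 2 monoketal; 3 (R)-1-phenylethylamine; 4 methyl vinyl ketone
Product: 7 (9R)-6,9-dimethyl-9-(3-oxobutyl)-1,4-dioxaspiro[4.5]decan-8-one (both C6 epimers; spiro C9 = route C1, spiro C6 = route C8), via imine 5 (not isolated), via adduct imine 6 (not isolated)
Conditions: (i) 3, p-TsOH (cat.), PhMe, reflux, Dean–Stark; (ii) 4, THF, rt; (iii) 20% aq. AcOH, rt
Reagents that add atoms: water, O
Why: Chiral-imine deracemising Michael addition: the imine reacts through its more substituted secondary enamine tautomer in a compact aza-ene-like transition state, and MVK bonds to C1 on the face away from the phenyl group of the (R)-auxiliary, which sets the C1 quaternary centre (the (S)-amine is the one that leads to the opposite sense), while the later C8 is untouched.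

Step 3
Reactants: 7 diketone (C8 epimer pair)
Product: 9 9,9-(ethylenedioxy)-1β,8β-dimethylbicyclo[4.4.0]dec-5-en-4-one, via ketol 8 (not isolated)
Conditions: NaOMe (0.3 equiv), MeOH, 60 °C; chromatography (C8 epimers)
Reagents that add atoms: none
Why: Intramolecular aldol addition of the methyl-ketone enolate to the ring carbonyl followed by E1cB dehydration (Robinson annulation) closes ring A without touching C1; the two C8 epimers are diastereomers of a rigid bicycle and are separated here.

Step 4
Reactants: 9 enone; 10 isopropylmagnesium chloride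
Product: 11 9,9-(ethylenedioxy)-4α-isopropyl-1β,8β-dimethylbicyclo[4.4.0]dec-5-en-4β-ol
Conditions: CeCl3 (anhydrous), 10, THF, −78 °C; then 9, −78 → 0 °C; H2O
Reagents that add atoms: none
Why: Organocerium 1,2-addition (suppresses enolisation and β-hydride reduction): the nucleophile should attack C4 axially on the α face, anti to the pseudo-axial C3–H bond and away from the axial C1 methyl, so that C4 carries β-OH (cis to the C1 methyl) and α-isopropyl.

Step 5
Reactants: 11 allylic alcohol
Product: 14 9,9-(ethylenedioxy)-4α-isopropyl-1β,8β-dimethyl-4β-(triethylsilyloxy)-cis-bicyclo[4.4.0]decane-5β,6β-diol, via osmate ester 12 (not isolated), via silylated osmate ester 13 (not isolated)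
Conditions: OsO4 (1.05 equiv), TMEDA (1.1 equiv), CH2Cl2, −78 °C; then Et3SiOTf, 2,6-lutidine, −78 → 0 °C; then H2N(CH2)2NH2, rt
Reagents that add atoms: osmium tetroxide, O=[Os](=O)(=O)=O; triethylsilyl trifluoromethanesulfonate, CC[Si](CC)(CC)OS(=O)(=O)C(F)(F)F
Why: Hydrogen-bond-directed dihydroxylation: OsO4·TMEDA accepts a hydrogen bond from O4–H and adds [3+2] to C5=C6 on the O4 (β) face, the α face also being screened by the pseudo-axial isopropyl group, which sets C5, C6 and the cis ring fusion; while O5 and O6 are locked in the inert osmate(VI) ester, O4–H is the only free hydroxyl and is silylated, and ligand exchange with ethylenediamine then frees the diol.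

Step 6
Reactants: 14 diol silyl ether
Product: 15 5-O-methanesulfonate of 14 (5β-OMs, 6β-OH, 4β-OSiEt3)
Conditions: MsCl, Et3N, CH2Cl2, −20 → 0 °C
Reagents that add atoms: methanesulfonyl chloride, CS(=O)(=O)Cl
Why: Sulfonylation through sulfene is confined to the only secondary hydroxyl (O5); the tertiary O6–H and the silyl ether are left alone and no stereocentre changes.

Step 7
Reactants: 15 mesylate
Product: 17 trans-fused 9,9-(ethylenedioxy)-4β-hydroxy-4α-isopropyl-1β,8β-dimethyl-5α-H-hydroazulen-6-one (route numbering), via silyl ether 16 (not isolated)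
Conditions: Et3Al (3 equiv), CH2Cl2, −78 → 0 °C; aq. Rochelle salt; then HF·pyridine, pyridine, THF, 0 °C
Reagents that add atoms: none
Why: Et3Al turns O6–H into an aluminium alkoxide and, as a Lewis acid, assists loss of the equatorial C5 mesylate; the C1–C6 bond, antiperiplanar to C5–OMs in the chair–chair conformer, migrates to C5 while C6=O forms, a semipinacol rearrangement of a 2-hydroxy sulfonate whose closest precedents are the organoaluminium-promoted pinacol-type shift of β-mesyloxy alcohols and the hydronaphthalene-to-hydroazulene contraction–expansion. Ring A becomes the cyclopentane through the new C1–C5 bond (ring contraction by a three-centre 1,2-shift, C6 leaving the ring) and ring B becomes the cycloheptanone by taking in C5 (one-carbon ring expansion); no Baldwin-type cyclisation is involved. The only new stereocentre, C5, is set by inversion because C1 enters anti to the leaving group, and C1 migrates with retention, so the cis-decalin with 5β-OMs becomes the trans-fused 5α-H hydroazulene with C4 untouched. The step needs C1 to migrate instead of C3: the O4 silyl ether is a much weaker donor than the O6 aluminium alkoxide, and quaternary C1 is the better migrating group. C5 has no β-hydrogen and the O4/O5/O6 array is all-cis, so elimination and epoxide closure are excluded. Buffered HF·pyridine then frees O4–H, which directs the next step.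

Step 8
Reactants: 17 β-hydroxy ketone
Product: 18 9,9-(ethylenedioxy)-4α-isopropyl-1β,8β-dimethyl-5α-H-hydroazulene-4β,6α-diol
Conditions: Me4NBH(OAc)3, MeCN/AcOH (1:1), −30 → 0 °C
Reagents that add atoms: none
Why: Evans–Saksena hydroxyl-directed reduction: O4 exchanges onto boron and hydride is delivered intramolecularly to the C6 carbonyl from the O4 (β) face, which should give the 6α-alcohol (1,3-anti to O4, anti to the C1 methyl).

Step 9
Reactants: 19 4-hydroxybenzoic acid
Product: 21 4-(tert-butyldimethylsilyloxy)benzoic acid, via bis-silyl ester 20 (not isolated)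
Conditions: TBSCl (2.2 equiv), imidazole, DMF, rt; then AcOH/H2O/THF, rt
Reagents that add atoms: tert-butyldimethylsilyl chloride, CC(C)(C)[Si](C)(C)Cl
Why: Exhaustive silylation followed by selective hydrolysis of the far more labile silyl ester leaves the phenol masked and the acid free.

Step 10
Reactants: 18 diol; 21 4-(tert-butyldimethylsilyloxy)benzoic acid
Product: 22 6α-[4-(tert-butyldimethylsilyloxy)benzoate] of 18
Conditions: DCC, DMAP (cat.), CH2Cl2, 0 °C → rt
Reagents that add atoms: none
Why: Steglich esterification acylates only the secondary C6–OH, the tertiary C4–OH being inert under these conditions; no stereocentre is touched.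

Step 11
Reactants: 22 ester ketal
Product: 23 C9 ketone of 22 (C8 now epimerisable, configuration immaterial)
Conditions: PPTS (cat.), acetone/H2O (9:1), 55 °C
Reagents that add atoms: water, O
Why: Mild acid-catalysed ketal hydrolysis frees the C9 ketone; pyridinium tosylate is too weak to dehydrate the tertiary alcohol or cleave the aryl silyl ether.

Step 12
Reactants: 23 ketone
Product: 24 C8=C9 trimethylsilyl enol ether of 23 carrying O4–SiMe3
Conditions: Me3SiCl, NaI, Et3N, MeCN, rt
Reagents that add atoms: chlorotrimethylsilane, C[Si](C)(C)Cl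
Why: Thermodynamic silyl enol ether formation with Me3SiI made in the flask favours the tetrasubstituted C8=C9 isomer and also silylates O4; the C9=C10 isomer cannot be dehydrogenated because C1 is quaternary, so it only returns ketone.

Step 13
Reactants: 24 enol silane
Product: 25 O4-trimethylsilyl, O-aryl-TBS derivative of the target (C7=C8–C9=O enone)
Conditions: Pd(OAc)2 (1.1 equiv), MeCN, rt
Reagents that add atoms: none
Why: Saegusa–Ito oxidation: transmetalation gives the C8 palladium enolate and syn β-hydride elimination towards C7 should give the conjugated endocyclic enone, which removes the C8 stereocentre.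

Step 14
Reactants: 25 silylated enone
Product: 26 lancerodiol p-hydroxybenzoate
Conditions: TBAF, AcOH (1:1), THF, 0 °C
Reagents that add atoms: none
Why: Buffered fluoride cleaves the aryl TBS ether and the tertiary TMS ether, while the acetic acid keeps the medium from touching the benzoate or enolising the γ-acyloxy enone.

Compound list
1 | 2,5-dimethylcyclohexane-1,4-dione (cis/trans mixture) | CC1CC(=O)C(C)CC1=O | starting material
2 | 6,9-dimethyl-1,4-dioxaspiro[4.5]decan-8-one (racemic, both diastereomers) | CC1CC2(OCCO2)C(C)CC1=O | intermediate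
3 | (R)-1-phenylethylamine | C[C@@H](N)c1ccccc1 | starting material
4 | methyl vinyl ketone | CC(=O)C=C | starting material
5 | N-[(R)-1-phenylethyl]imine of 2 | C[C@@H](N=C1CC(C)C2(OCCO2)CC1C)c1ccccc1 | intermediate (not isolated)
6 | Michael-adduct imine (C1 quaternary, 3-oxobutyl chain) | C[C@@H](N=C1CC(C)C2(OCCO2)C[C@@]1(C)CCC(C)=O)c1ccccc1 | intermediate (not isolated)
7 | (9R)-6,9-dimethyl-9-(3-oxobutyl)-1,4-dioxaspiro[4.5]decan-8-one, both C6 (route C8) epimers | CC(=O)CC[C@]1(C)CC2(OCCO2)C(C)CC1=O | intermediate
8 | aldol ketol (C6 carbinol, C4 ketone; carbinol configuration immaterial) | CC1CC2(O)CC(=O)CC[C@]2(C)CC13OCCO3 | intermediate (not isolated)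
9 | 9,9-(ethylenedioxy)-1β,8β-dimethylbicyclo[4.4.0]dec-5-en-4-one | C[C@H]1CC2=CC(=O)CC[C@]2(C)CC13OCCO3 | intermediate
10 | isopropylmagnesium chloride | CC(C)[Mg]Cl | starting material
11 | 9,9-(ethylenedioxy)-4α-isopropyl-1β,8β-dimethylbicyclo[4.4.0]dec-5-en-4β-ol | C[C@H]1CC2=C[C@](O)(C(C)C)CC[C@]2(C)CC13OCCO3 | intermediate
12 | osmate(VI) ester of the 5β,6β-diol, TMEDA adduct, O4–H free | C[C@H]1C[C@]2(O4)[C@@H](O[Os]4(=O)=O)[C@](O)(C(C)C)CC[C@]2(C)CC13OCCO3.CN(C)CCN(C)C | intermediate (not isolated)
13 | O4-triethylsilyl ether of 12 | C[C@H]1C[C@]2(O4)[C@@H](O[Os]4(=O)=O)[C@](O[Si](CC)(CC)CC)(C(C)C)CC[C@]2(C)CC13OCCO3.CN(C)CCN(C)C | intermediate (not isolated)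
14 | cis-decalin 5β,6β-diol 4β-triethylsilyl ether | C[C@H]1C[C@]2(O)[C@@H](O)[C@](O[Si](CC)(CC)CC)(C(C)C)CC[C@]2(C)CC13OCCO3 | intermediate
15 | 5-O-mesylate of 14 (key-step precursor) | C[C@H]1C[C@]2(O)[C@@H](OS(C)(=O)=O)[C@](O[Si](CC)(CC)CC)(C(C)C)CC[C@]2(C)CC13OCCO3 | intermediate
16 | trans-fused hydroazulen-6-one 9-ketal, 4β-triethylsilyl ether (key-step product) | C[C@H]1CC(=O)[C@@H]2[C@](C)(CC[C@@]2(O[Si](CC)(CC)CC)C(C)C)CC13OCCO3 | intermediate (not isolated)
17 | trans-fused 4β-hydroxy-4α-isopropyl-1β,8β-dimethylhydroazulen-6-one 9-ketal | C[C@H]1CC(=O)[C@@H]2[C@](C)(CC[C@@]2(O)C(C)C)CC13OCCO3 | intermediate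
18 | 4β,6α-diol 9-ketal | C[C@H]1C[C@H](O)[C@@H]2[C@](C)(CC[C@@]2(O)C(C)C)CC13OCCO3 | intermediate
19 | 4-hydroxybenzoic acid | O=C(O)c1ccc(O)cc1 | starting material
20 | tert-butyldimethylsilyl 4-(tert-butyldimethylsilyloxy)benzoate | CC(C)(C)[Si](C)(C)OC(=O)c1ccc(O[Si](C)(C)C(C)(C)C)cc1 | intermediate (not isolated)
21 | 4-(tert-butyldimethylsilyloxy)benzoic acid | CC(C)(C)[Si](C)(C)Oc1ccc(C(=O)O)cc1 | intermediate
22 | 6α-[4-(TBS-oxy)benzoate] of 18 | C[C@H]1C[C@H](OC(=O)c3ccc(O[Si](C)(C)C(C)(C)C)cc3)[C@@H]2[C@](C)(CC[C@@]2(O)C(C)C)CC14OCCO4 | intermediate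
23 | C9 ketone of 22 (C8 unspecified) | CC1C[C@H](OC(=O)c3ccc(O[Si](C)(C)C(C)(C)C)cc3)[C@@H]2[C@](C)(CC[C@@]2(O)C(C)C)CC1=O | intermediate
24 | C8=C9 trimethylsilyl enol ether, O4–SiMe3 | CC1=C(O[Si](C)(C)C)C[C@@]2(C)CC[C@@](O[Si](C)(C)C)(C(C)C)[C@@H]2[C@@H](OC(=O)c3ccc(O[Si](C)(C)C(C)(C)C)cc3)C1 | intermediate
25 | O4-TMS, O-aryl-TBS protected target | CC1=C[C@H](OC(=O)c3ccc(O[Si](C)(C)C(C)(C)C)cc3)[C@@H]2[C@](C)(CC[C@@]2(O[Si](C)(C)C)C(C)C)CC1=O | intermediate
26 | lancerodiol p-hydroxybenzoate | CC1=C[C@H](OC(=O)c2ccc(O)cc2)[C@@H]2[C@](C)(CC[C@@]2(O)C(C)C)CC1=O | target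

Total step count: 14. Longest linear sequence: 13 (steps 1–8 and 10–14; step 9 is a one-step side branch).

Steps most likely to fail

Step 7. Ionisation of the secondary mesylate, which is flanked by two oxygenated quaternary carbons, may be too slow at temperatures where the aluminium reagent spares the ketal and the silyl ether. On forcing, the silyl ether oxygen could begin to drive the C3 shift. The fallback drops the promoter and uses a stronger nucleofuge; it sets out from 14 and returns at 16. Diol 14 is treated with Tf2O and 2,6-di-tert-butyl-4-methylpyridine in CH2Cl2 at −78 °C. The secondary O5 triflate F3 should ionise on warming to about −20 °C with the neutral O6–H as the only push, the triflate-triggered ring contraction familiar from pyranoside chemistry. This gives 16, which is desilylated as in step 7.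

Step 5. Silylation of the hindered O4–H on the osmium complex may be incomplete, the silyl triflate may attack the osmate, or the silyl group may migrate from O4 to O5 once the diol is set free. Slow osmylation of the doubly neopentyl alkene is a further concern. The fallback dispenses with O4 protection; it sets out from 11 and returns at 17. The osmate ester from 11 is cleaved directly with ethylenediamine to the 4β,5β,6β-triol F1. MsCl/Et3N sulfonylates only the secondary O5 to give the triol 5-mesylate F2. Et3Al (CH2Cl2, −78 → 0 °C) converts both tertiary hydroxyls into aluminium alkoxides, and the shift then relies on the higher migratory aptitude of quaternary C1 over the C3 methylene, giving 17 directly.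

Step 13. β-Hydride loss may occur from the C8 methyl group (exocyclic methylene ketone) instead of from C7, and conversion will be low if part of the enol silane is the C9=C10 isomer. The fallback replaces palladium by halogenation–dehydrohalogenation; it sets out from 24 and returns at 25. NBS in THF at 0 °C brominates enol silane 24 at C8 to give the 8-bromo ketone F4. Li2CO3/LiBr in DMF at about 100 °C then eliminates HBr under equilibrating conditions, which favour the endocyclic conjugated enone 25. Loss of a silyl group on the way is immaterial because step 14 removes both.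

Further compounds
F1 | step 5 | 9,9-(ethylenedioxy)-4α-isopropyl-1β,8β-dimethyl-cis-bicyclo[4.4.0]decane-4β,5β,6β-triol | C[C@H]1C[C@]2(O)[C@@H](O)[C@](O)(C(C)C)CC[C@]2(C)CC13OCCO3
F2 | step 5 | 5-O-mesylate of triol F1 (O4–H and O6–H free) | C[C@H]1C[C@]2(O)[C@@H](OS(C)(=O)=O)[C@](O)(C(C)C)CC[C@]2(C)CC13OCCO3
F3 | step 7 | 5-O-triflate of diol 14 | C[C@H]1C[C@]2(O)[C@@H](OS(=O)(=O)C(F)(F)F)[C@](O[Si](CC)(CC)CC)(C(C)C)CC[C@]2(C)CC13OCCO3
F4 | step 13 | 8-bromo-9-ketone from 24 (O4–SiMe3, aryl O–TBS) | CC1(Br)C[C@H](OC(=O)c3ccc(O[Si](C)(C)C(C)(C)C)cc3)[C@@H]2[C@](C)(CC[C@@]2(O[Si](C)(C)C)C(C)C)CC1=O
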